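Plan
1. Retrosynthesis: the fifteen phenolic O–H bonds are masked as methyl ethers; the benzylic C–H bonds at the two methines that carry the outer dihydrobenzofuranyl group and the 4-hydroxyphenyl group of the seven-ring half go back to tertiary carbinols, the aryl–C bonds behind them to ketones, and the bond from the linker CH(Ar) to the eight-membered ring to a Michael pair.
2. Enabling feature: in the eight-membered carbocycle the methine bearing a 4-hydroxyphenyl group is bonded on one side to an aromatic carbon of a resorcinol ring and on the other to the methine that carries the outer dihydrobenzofuranyl group (a former carbonyl carbon), so the ring is the ArCH homologue of a seven-membered aryl ketone and is cut at the two bonds of that ArCH carbon.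
3. What remains is an eight-membered α-aryl ketone, the benzylidene derivative of the seven-membered ketone and an aryl bromide; all three come from one enantiopure trans-2,3-diaryl-4-bromo-dihydrobenzofuran.
4. Forward: dihydrofuran ring by rhodium carbene C–H insertion, seven-membered ketone by Friedel–Crafts acylation, eight-membered ketone by diazo ring expansion; a Michael addition then joins the second seven-ring ketone through the linker, two aryl additions and one double ionic deoxygenation complete the skeleton, and BBr3 frees the phenols.
5. Stereochemistry: the catalytic C–H insertion sets C3 of the dihydrofuran (C2 is equilibrated to trans) and this unit is used three times; the ring-expansion methine follows from ligand and substrate, the linker and its ring neighbour from the Michael addition, the α-carbon of the second ketone from equilibration, and the last two methines from hydride delivery anti to the linker.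

Key step: step 12

Assumption: the L-pipecolic acid-derived N,N'-dioxide (step 12) is taken to be the antipode whose sense of induction gives the configuration drawn; if that sense is the reverse, its mirror-image form is used and nothing else changes. The enantiomer of Rh2(PTAD)4 that gives 9 is used in step 5.

Step 1
Reactants: 1 1-bromo-3,5-dimethoxybenzene; 2 3,5-dimethoxybenzoyl chloride
Product: 3 (2-bromo-4,6-dimethoxyphenyl)(3,5-dimethoxyphenyl)methanone
Conditions: AlCl3, CH2Cl2, 0 °C
Reagents that add atoms: none
Why: Friedel–Crafts acylation, in which the acylium ion enters para to one methoxy group and ortho to the other (next to bromine) because the position between the two methoxy groups is the crowded one, while the ring of 2 is deactivated by its own carbonyl.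

Step 2
Reactants: 3 (2-bromo-4,6-dimethoxyphenyl)(3,5-dimethoxyphenyl)methanone
Product: 4 (2-bromo-6-hydroxy-4-methoxyphenyl)(3,5-dimethoxyphenyl)methanone
Conditions: BCl3, CH2Cl2, −78 → 0 °C
Reagents that add atoms: none
Why: Chelation-directed Lewis-acid demethylation, in which boron bound to the ketone oxygen cleaves only the methyl ether ortho to the carbonyl.

Step 3
Reactants: 4 (2-bromo-6-hydroxy-4-methoxyphenyl)(3,5-dimethoxyphenyl)methanone; 5 4-methoxybenzyl chloride
Product: 6 [2-bromo-4-methoxy-6-(4-methoxybenzyloxy)phenyl](3,5-dimethoxyphenyl)methanone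
Conditions: K2CO3, Bu4NI (cat.), DMF, 60 °C
Reagents that add atoms: none
Why: Williamson ether synthesis on the only phenol, which installs the benzylic CH2 that later becomes C2 of the dihydrofuran.

Step 4
Reactants: 6 [2-bromo-4-methoxy-6-(4-methoxybenzyloxy)phenyl](3,5-dimethoxyphenyl)methanone
Product: 7 hydrazone of ketone 6
Conditions: N2H4·H2O, AcOH (cat.), n-BuOH, 110 °C
Reagents that add atoms: hydrazine (NN)
Why: Hydrazone condensation, run under forcing conditions because the benzophenone is ortho,ortho'-disubstituted on one ring; the aryl bromide and the ethers are inert to hydrazine, and no ester is present yet.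

Step 5
Reactants: 7 hydrazone of ketone 6
Product: 9 (2S,3R)-4-bromo-3-(3,5-dimethoxyphenyl)-6-methoxy-2-(4-methoxyphenyl)-2,3-dihydrobenzofuran (cis), via diaryldiazomethane 8 (not isolated)
Conditions: MnO2, CH2Cl2, 0 °C, filter; the appropriate enantiomer of Rh2(PTAD)4 (1 mol %), CH2Cl2, −20 °C → rt
Reagents that add atoms: none
Why: Dehydrogenation of the hydrazone gives the diaryldiazomethane, and the donor/donor rhodium carbene then undergoes intramolecular C–H insertion into the benzylic ether CH2 to close the five-membered ring; the chiral carboxylate ligands are expected to fix C3 as R, and the concerted insertion places the two aryl groups cis.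

Step 6
Reactants: 9 (2S,3R)-4-bromo-3-(3,5-dimethoxyphenyl)-6-methoxy-2-(4-methoxyphenyl)-2,3-dihydrobenzofuran
Product: 10 (2R,3R)-4-bromo-3-(3,5-dimethoxyphenyl)-6-methoxy-2-(4-methoxyphenyl)-2,3-dihydrobenzofuran (trans)
Conditions: CF3CO2H, CH2Cl2, 0 °C → rt
Reagents that add atoms: none
Why: Acid-mediated epimerisation, in which reversible ionisation of the C2–O bond to the 4-methoxybenzylic cation and reclosure by the phenol oxygen inverts C2 only and should give the thermodynamically preferred 2,3-trans isomer with C3 untouched.

Step 7
Reactants: 10 (2R,3R)-4-bromo-dihydrobenzofuran; 11 ethyl bromozincacetate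
Product: 12 ethyl 2-[(2R,3R)-3-(3,5-dimethoxyphenyl)-6-methoxy-2-(4-methoxyphenyl)-2,3-dihydrobenzofuran-4-yl]acetate
Conditions: Pd2(dba)3 (2.5 mol %), XPhos (10 mol %), THF, 65 °C
Reagents that add atoms: none
Why: Negishi-type coupling of a Reformatsky reagent (α-arylation of a zinc ester enolate) after oxidative addition of the aryl bromide to zerovalent palladium; neither stereocentre is involved.

Step 8
Reactants: 12 ethyl arylacetate
Product: 13 2-[(2R,3R)-3-(3,5-dimethoxyphenyl)-6-methoxy-2-(4-methoxyphenyl)-2,3-dihydrobenzofuran-4-yl]acetic acid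
Conditions: LiOH, THF/MeOH/H2O, rt; then 1 M HCl
Reagents that add atoms: lithium hydroxide ([Li+].[OH-])
Why: Ester saponification under basic conditions, to which the dihydrobenzofuran and its stereocentres are inert.

Step 9
Reactants: 13 arylacetic acid
Product: 15 seven-membered aryl ketone fused to the (R,R)-trans-dihydrofuran, via mixed trifluoroacetic anhydride 14 (not isolated)
Conditions: (CF3CO)2O, CH2Cl2, 0 °C → rt
Reagents that add atoms: none
Why: Intramolecular Friedel–Crafts acylation through the mixed anhydride, in which the acyl carbon can reach only the ortho carbon of the pendant 3,5-dimethoxyphenyl ring (ortho and para to methoxy groups) and so closes the seven-membered ketone.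

Step 10
Reactants: 16 4-methoxybenzaldehyde
Product: 17 4-methoxybenzaldehyde hydrazone
Conditions: N2H4·H2O (excess), EtOH, 0 °C → rt
Reagents that add atoms: hydrazine (NN)
Why: Hydrazone condensation, with excess hydrazine to suppress azine formation.

Step 11
Reactants: 17 4-methoxybenzaldehyde hydrazone
Product: 18 (4-methoxyphenyl)diazomethane (cold CH2Cl2 solution)
Conditions: MnO2, MgSO4, CH2Cl2, −20 °C; cold filtration, used at once
Reagents that add atoms: none
Why: Dehydrogenation of a hydrazone to the aryldiazomethane; the electron-rich diazo compound is kept cold and dilute and is not stored.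

Step 12
Reactants: 15 seven-membered aryl ketone; 18 (4-methoxyphenyl)diazomethane
Product: 20 eight-membered α-(4-methoxyphenyl) ketone fused to the (R,R)-trans-dihydrofuran with the new CH(Ar) carbon S, via diazonium alkoxide 19 (not isolated)
Conditions: Sc(OTf)3 (10 mol %), chiral N,N'-dioxide ligand (L-pipecolic acid-derived, 2,6-diisopropylanilide arms; 12 mol %), 4 Å MS, CH2Cl2, −40 °C, slow addition of 18
Reagents that add atoms: none
Why: The scandium triflate/N,N'-dioxide complex binds the ketone oxygen together with the neighbouring methoxy group, the nucleophilic diazo carbon adds to the carbonyl carbon to give the diazonium alkoxide 19, and the aryl ring then shifts to that carbon anti to the departing N2, which places the ArCH unit between arene and carbonyl. The closest known reaction type is the Lewis acid-catalysed one-carbon homologation of cyclic ketones with aryldiazomethanes to α-aryl cycloalkanones. The eight-membered ring is formed by ring enlargement and not by cyclisation: the aryl–C(=O) bond of the seven-membered ring is exchanged for the pair CH(Ar)–arene and CH(Ar)–C(=O). The new stereocentre is defined when the diazo carbon bonds to the ketone on the face left open by the ligand and by the adjacent trans-fused dihydrofuran and the aryl shift follows with inversion at that carbon; the matched ligand antipode and the substrate bias are expected to give the S centre. The step needs aryl rather than CH2 migration, which is secured by the methoxy groups ortho and para to the migrating carbon, and single insertion, which is secured by the greater hindrance of the α,α'-disubstituted product ketone.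

Step 13
Reactants: 15 seven-membered aryl ketone; 16 4-methoxybenzaldehyde
Product: 21 (E)-α-(4-methoxybenzylidene) derivative of ketone 15
Conditions: KOH, EtOH, rt
Reagents that add atoms: none
Why: Claisen–Schmidt (crossed aldol) condensation at the only enolisable position, in which E1cB loss of water should give the E enone with the anisyl group turned away from the carbonyl; no stereocentre is formed and the existing ones are not acidic.

Step 14
Reactants: 20 eight-membered α-aryl ketone; 21 benzylidene ketone
Product: 24 keto silyl enol ether (Michael adduct: CH2 carbon of 20 bonded to the linker CH(4-methoxyphenyl) whose other neighbour is the α-carbon of the Me3Si enol ether of the seven-ring ketone), via lithium enolate 22 (not isolated), via adduct lithium enolate 23 (not isolated)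
Conditions: LiN(i-Pr)2 (1.05 equiv), THF, −78 °C; 21, −78 → −40 °C; Me3SiCl, −78 °C
Reagents that add atoms: chlorotrimethylsilane (C[Si](C)(C)Cl)
Why: Kinetic deprotonation at the less hindered CH2 and Michael addition of the lithium enolate to the non-enolisable benzylidene ketone, with O-silylation of the resulting aryl-ketone enolate so that only the eight-ring carbonyl stays free; the bond is expected to form on the enolate face opposite the aryl group of the other α-carbon, through a lithium-bridged transition state with the s-cis enone in which the anisyl group points away from the eight-membered ring, which sets the ring carbon and the linker carbon as drawn.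

Step 15
Reactants: 24 keto silyl enol ether; 10 (2R,3R)-4-bromo-dihydrobenzofuran
Product: 27 δ-hydroxy ketone (outer dihydrobenzofuranyl carbinol on the eight-membered ring with the seven-ring ketone released), via aryllithium 25 (not isolated), via lithium alkoxide 26 (not isolated)
Conditions: 10, t-BuLi (2 equiv), THF, −78 °C; then 24 and CeCl3, THF, −78 °C; then K2CO3, MeOH, 0 °C
Reagents that add atoms: none
Why: Halogen–lithium exchange and cerium-assisted 1,2-addition of the aryllithium to the hindered, enolisable ketone, followed by methanolysis of the silyl enol ether; the carbinol configuration is immaterial because it is erased in step 17, and the α-carbon of the released ketone is protonated under equilibrating conditions, which is expected to leave its branched substituent pseudo-equatorial on the ring face that also holds the furan C2 carbon.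

Step 16
Reactants: 27 δ-hydroxy ketone; 28 4-methoxyphenylmagnesium bromide
Product: 29 bis(tertiary carbinol) carrying the complete carbon skeleton
Conditions: CeCl3, THF, −78 → 0 °C (28, 3 equiv); H2O
Reagents that add atoms: none
Why: Grignard addition in the presence of CeCl3 to an enolisable, ortho-substituted aryl ketone, with the first equivalent consumed by the tertiary hydroxyl; the configuration of the new carbinol is again of no consequence.

Step 17
Reactants: 29 bis(tertiary carbinol)
Product: 30 pentadeca-O-methyl ether of the target
Conditions: Et3SiH (10 equiv), CF3CO2H, CH2Cl2, −40 °C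
Reagents that add atoms: none
Why: Ionic deoxygenation of two tertiary benzylic alcohols, in which each carbinol ionises to a cation stabilised by alkoxy-substituted aryl groups and should accept hydride on the face opposite the linker carbon on the neighbouring ring atom, placing each new aryl group cis to the linker in its ring; the low temperature keeps the 2-aryl-dihydrofuran C–O bonds closed.

Step 18
Reactants: 30 pentadeca-O-methyl ether
Product: 31 CNP0184494.1
Conditions: BBr3 (excess), CH2Cl2, −78 → 0 °C; MeOH, H2O
Reagents that add atoms: none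
Why: Lewis-acid cleavage of all fifteen aryl methyl ethers; the three trans-2-aryl-dihydrobenzofurans are already in their preferred configuration, so reversible C–O ionisation is harmless, and no other stereocentre is labile.

Compound list
1 | 1-bromo-3,5-dimethoxybenzene | COc1cc(Br)cc(OC)c1 | starting material
2 | 3,5-dimethoxybenzoyl chloride | COc1cc(cc(OC)c1)C(Cl)=O | starting material
3 | (2-bromo-4,6-dimethoxyphenyl)(3,5-dimethoxyphenyl)methanone | COc1cc(OC)cc(c1)C(=O)c1c(Br)cc(OC)cc1OC | intermediate
4 | (2-bromo-6-hydroxy-4-methoxyphenyl)(3,5-dimethoxyphenyl)methanone | COc1cc(OC)cc(c1)C(=O)c1c(Br)cc(OC)cc1O | intermediate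
5 | 4-methoxybenzyl chloride | COc1ccc(CCl)cc1 | starting material
6 | [2-bromo-4-methoxy-6-(4-methoxybenzyloxy)phenyl](3,5-dimethoxyphenyl)methanone | COc1cc(OC)cc(c1)C(=O)c1c(Br)cc(OC)cc1OCc1ccc(OC)cc1 | intermediate
7 | hydrazone of 6 (C=N geometry not defined) | COc1cc(OC)cc(c1)C(=NN)c1c(Br)cc(OC)cc1OCc1ccc(OC)cc1 | intermediate
8 | [2-bromo-4-methoxy-6-(4-methoxybenzyloxy)phenyl](3,5-dimethoxyphenyl)diazomethane | COc1cc(OC)cc(c1)C(=[N+]=[N-])c1c(Br)cc(OC)cc1OCc1ccc(OC)cc1 | intermediate
9 | (2S,3R)-4-bromo-3-(3,5-dimethoxyphenyl)-6-methoxy-2-(4-methoxyphenyl)-2,3-dihydrobenzofuran (cis) | Brc1cc(OC)cc2c1[C@@H](c1cc(OC)cc(OC)c1)[C@@H](c1ccc(OC)cc1)O2 | intermediate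
10 | (2R,3R)-4-bromo-3-(3,5-dimethoxyphenyl)-6-methoxy-2-(4-methoxyphenyl)-2,3-dihydrobenzofuran (trans) | Brc1cc(OC)cc2c1[C@@H](c1cc(OC)cc(OC)c1)[C@H](c1ccc(OC)cc1)O2 | intermediate
11 | ethyl bromozincacetate, (2-ethoxy-2-oxoethyl)zinc bromide | CCOC(=O)C[Zn]Br | starting material
12 | ethyl 2-[(2R,3R)-3-(3,5-dimethoxyphenyl)-6-methoxy-2-(4-methoxyphenyl)-2,3-dihydrobenzofuran-4-yl]acetate | CCOC(=O)Cc1cc(OC)cc2c1[C@@H](c1cc(OC)cc(OC)c1)[C@H](c1ccc(OC)cc1)O2 | intermediate
13 | 2-[(2R,3R)-3-(3,5-dimethoxyphenyl)-6-methoxy-2-(4-methoxyphenyl)-2,3-dihydrobenzofuran-4-yl]acetic acid | OC(=O)Cc1cc(OC)cc2c1[C@@H](c1cc(OC)cc(OC)c1)[C@H](c1ccc(OC)cc1)O2 | intermediate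
14 | mixed anhydride of 13 with trifluoroacetic acid | FC(F)(F)C(=O)OC(=O)Cc1cc(OC)cc2c1[C@@H](c1cc(OC)cc(OC)c1)[C@H](c1ccc(OC)cc1)O2 | intermediate
15 | seven-membered aryl ketone fused to the trans-dihydrofuran (furan C2 and C3 both R; C=O on the dimethoxyaryl ring, CH2 on the benzofuran arene) | O=C1Cc2cc(OC)cc3c2[C@@H](c2cc(OC)cc(OC)c21)[C@H](c1ccc(OC)cc1)O3 | intermediate
16 | 4-methoxybenzaldehyde | COc1ccc(C=O)cc1 | starting material
17 | 4-methoxybenzaldehyde hydrazone (E) | COc1ccc(/C=N/N)cc1 | intermediate
18 | (4-methoxyphenyl)diazomethane | COc1ccc(C=[N+]=[N-])cc1 | intermediate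
19 | scandium-bound diazonium alkoxide from 15 and 18 (the two transient centres not defined) | [O-]C1(C([N+]#N)c2ccc(OC)cc2)Cc2cc(OC)cc3c2[C@@H](c2cc(OC)cc(OC)c21)[C@H](c1ccc(OC)cc1)O3 | intermediate
20 | eight-membered α-(4-methoxyphenyl) ketone fused to the trans-dihydrofuran (furan C2 and C3 R; CH(Ar) carbon S, between the dimethoxyaryl ring and C=O) | O=C1Cc2cc(OC)cc3c2[C@@H](c2cc(OC)cc(OC)c2[C@@H]1c1ccc(OC)cc1)[C@H](c1ccc(OC)cc1)O3 | intermediate
21 | (E)-α-(4-methoxybenzylidene) derivative of ketone 15 | O=C1/C(=C/c2ccc(OC)cc2)c2cc(OC)cc3c2[C@@H](c2cc(OC)cc(OC)c21)[C@H](c1ccc(OC)cc1)O3 | intermediate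
22 | lithium enolate of 20 on its CH2 side | [Li]OC1=Cc2cc(OC)cc3c2[C@@H](c2cc(OC)cc(OC)c2[C@@H]1c1ccc(OC)cc1)[C@H](c1ccc(OC)cc1)O3 | intermediate
23 | lithium enolate of the Michael adduct (enolate of the seven-ring ketone; eight-ring ketone free) | [Li]OC=2c3c(OC)cc(OC)cc3[C@@H]3c4c(cc(OC)cc4C2[C@H](c2ccc(OC)cc2)[C@H]2c4cc(OC)cc5c4[C@@H](c4cc(OC)cc(OC)c4[C@H](c4ccc(OC)cc4)C2=O)[C@H](c2ccc(OC)cc2)O5)O[C@H]3c2ccc(OC)cc2 | intermediate
24 | keto silyl enol ether: Michael adduct with the eight-ring ketone free and the seven-ring ketone as its Me3Si enol ether | C[Si](C)(C)OC=2c3c(OC)cc(OC)cc3[C@@H]3c4c(cc(OC)cc4C2[C@H](c2ccc(OC)cc2)[C@H]2c4cc(OC)cc5c4[C@@H](c4cc(OC)cc(OC)c4[C@H](c4ccc(OC)cc4)C2=O)[C@H](c2ccc(OC)cc2)O5)O[C@H]3c2ccc(OC)cc2 | intermediate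
25 | (2R,3R)-3-(3,5-dimethoxyphenyl)-6-methoxy-2-(4-methoxyphenyl)-2,3-dihydrobenzofuran-4-yllithium | [Li]c1cc(OC)cc2c1[C@@H](c1cc(OC)cc(OC)c1)[C@H](c1ccc(OC)cc1)O2 | intermediate
26 | lithium alkoxide from addition of 25 to the eight-ring ketone of 24 (carbinol centre not defined; silyl enol ether intact) | C[Si](C)(C)OC=2c3c(OC)cc(OC)cc3[C@@H]3c4c(cc(OC)cc4C2[C@H](c2ccc(OC)cc2)[C@H]2c4cc(OC)cc5c4[C@@H](c4cc(OC)cc(OC)c4[C@H](c4ccc(OC)cc4)C2(O[Li])c2cc(OC)cc4c2[C@@H](c2cc(OC)cc(OC)c2)[C@H](c2ccc(OC)cc2)O4)[C@H](c2ccc(OC)cc2)O5)O[C@H]3c2ccc(OC)cc2 | intermediate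
27 | δ-hydroxy ketone: tertiary carbinol bearing the outer dihydrobenzofuranyl group on the eight-membered ring (carbinol centre not defined), seven-ring aryl ketone free, its α-carbon configured as in the target; may sit in equilibrium with its cyclic hemiketal | O=C2c3c(OC)cc(OC)cc3[C@@H]3c4c(cc(OC)cc4[C@H]2[C@H](c2ccc(OC)cc2)[C@H]2c4cc(OC)cc5c4[C@@H](c4cc(OC)cc(OC)c4[C@H](c4ccc(OC)cc4)C2(O)c2cc(OC)cc4c2[C@@H](c2cc(OC)cc(OC)c2)[C@H](c2ccc(OC)cc2)O4)[C@H](c2ccc(OC)cc2)O5)O[C@H]3c2ccc(OC)cc2 | intermediate
28 | 4-methoxyphenylmagnesium bromide | COc1ccc([Mg]Br)cc1 | starting material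
29 | bis(tertiary carbinol): 27 after addition of the 4-methoxyphenyl group to the seven-ring ketone (both carbinol centres not defined) | COc1ccc(C2(O)c3c(OC)cc(OC)cc3[C@@H]3c4c(cc(OC)cc4[C@H]2[C@H](c2ccc(OC)cc2)[C@H]2c4cc(OC)cc5c4[C@@H](c4cc(OC)cc(OC)c4[C@H](c4ccc(OC)cc4)C2(O)c2cc(OC)cc4c2[C@@H](c2cc(OC)cc(OC)c2)[C@H](c2ccc(OC)cc2)O4)[C@H](c2ccc(OC)cc2)O5)O[C@H]3c2ccc(OC)cc2)cc1 | intermediate
30 | pentadeca-O-methyl ether of the target | COc1ccc([C@H]2c3c(OC)cc(OC)cc3[C@@H]3c4c(cc(OC)cc4[C@H]2[C@H](c2ccc(OC)cc2)[C@H]2c4cc(OC)cc5c4[C@@H](c4cc(OC)cc(OC)c4[C@H](c4ccc(OC)cc4)[C@H]2c2cc(OC)cc4c2[C@@H](c2cc(OC)cc(OC)c2)[C@H](c2ccc(OC)cc2)O4)[C@H](c2ccc(OC)cc2)O5)O[C@H]3c2ccc(OC)cc2)cc1 | intermediate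
31 | CNP0184494.1 | Oc1ccc([C@H]2c3c(O)cc(O)cc3[C@@H]3c4c(cc(O)cc4[C@H]2[C@H](c2ccc(O)cc2)[C@H]2c4cc(O)cc5c4[C@@H](c4cc(O)cc(O)c4[C@H](c4ccc(O)cc4)[C@H]2c2cc(O)cc4c2[C@@H](c2cc(O)cc(O)c2)[C@H](c2ccc(O)cc2)O4)[C@H](c2ccc(O)cc2)O5)O[C@H]3c2ccc(O)cc2)cc1 | target

Total step count: 18. Longest linear sequence: 15 steps (steps 1–9, 12, 14–18).

Steps most likely to fail

Step 14. The enolate may form on the more acidic CH(Ar) side by proton transfer, the very crowded adduct may revert by retro-Michael reaction before it is silylated, and the facial selectivity at the linker carbon rests on substrate control alone.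

Step 12. The Lewis acid may decompose the electron-rich diazo compound faster than it adds to the deactivated ortho,para-dimethoxyaryl ketone. The benzylic CH2 may migrate in competition with the aryl ring. The acidic CH(Ar) centre may epimerise on the catalyst. Fallback, setting out from 15 (and 5) and coming back at 20: 5 and PhSeNa in EtOH would give 4-methoxybenzyl phenyl selenide F1. Its lithium anion (LiN(i-Pr)2, THF, −78 °C) would be added to 15 in the presence of CeCl3 to give the β-hydroxy selenide F2. AgBF4 in CH2Cl2 would then turn selenium into a leaving group on the exocyclic carbon. The same dimethoxyaryl ring would shift in a semipinacol rearrangement to give 20, whose CH(Ar) centre could be equilibrated with mild base.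

Step 17. The long-lived benzylic cations may lose a proton to the neighbouring methines and be re-protonated, which would scramble those centres. Hydride may enter from the wrong face. The acid/silane couple may open the 2-aryl-dihydrofurans reductively. Fallback, setting out from 29 and coming back at 30: the two carbinols would be deoxygenated through radicals instead of cations. Cp2TiCl, made from Cp2TiCl2 and Mn dust, with 2,4,6-collidine hydrochloride in THF at reflux, would cleave each benzylic C–O bond homolytically. The benzylic radical would be captured by a second titanium centre and the resulting benzyl–titanium bond protonated from the less hindered face. No acid strong enough to ionise the dihydrofurans is present and no new compound is made (F0).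

Further compounds
F1 | step 12 | 4-methoxybenzyl phenyl selenide | COc1ccc(C[Se]c2ccccc2)cc1
F2 | step 12 | β-hydroxy selenide from 15 (carbinol and selenide carbons not defined) | OC1(C([Se]c2ccccc2)c2ccc(OC)cc2)Cc2cc(OC)cc3c2[C@@H](c2cc(OC)cc(OC)c21)[C@H](c1ccc(OC)cc1)O3
F0 | step 17 | none | none
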